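(The data are calculated with constants of no real substance; noise was put on by code.)

A stirred vessel holds electrophile and free base while nucleophile runs in at a steady rate over 3.0 min, and two earlier runs stand beside the two new flasks, zeta and beta.

| flask | electrophile | nucleophile | free base | remark | time |
|---|---|---|---|---|---|
| Tuesday's | 0.020 M | 1.1 equiv (fed, over 3.0 min) | 1.4 equiv | run made earlier |  |
| Wednesday's | 0.020 M | 1.1 equiv (fed, over 3.0 min) | 2.6 equiv | run made earlier |  |
| zeta | 0.020 M | 1.10 equiv (fed, over 3.0 min) | 1.10 equiv |  | 12 min |
| beta | 0.020 M | 1.10 equiv (fed, over 3.0 min) | 2.20 equiv |  | 12 min |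

| run | time / min | electrophile / % | product / % |
|---|---|---|---|
| Tuesday's | 0.833 | 95.7 | 4.7 |
| Tuesday's | 2.50 | 69.3 | 30.0 |
| Tuesday's | 4.00 | 49.4 | 51.8 |
| Tuesday's | 6.00 | 35.9 | 64.0 |
| Tuesday's | 10.0 | 24.5 | 74.2 |
| Tuesday's | 12.0 | 23.2 | 77.7 |
| Wednesday's | 1.00 | 93.3 | 6.7 |
| Wednesday's | 1.50 | 85.9 | 13.3 |
| Wednesday's | 2.50 | 69.9 | 30.8 |
| Wednesday's | 4.00 | 47.6 | 51.3 |
| Wednesday's | 8.00 | 29.8 | 71.2 |
| Wednesday's | 12.0 | 22.1 | 77.4 |

(scatter of a reading: 0.5 percentage points)

- what was read earlier has a scatter of 0.5 percentage points, one standard deviation

- part of the electrophile that has reacted at the end, zeta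
- part of the electrophile that has reacted at the end, beta
- what raising the equivalents of free base from its lowest to its highest value here does to the part of the electrophile that has reacted (changes below 5 percentage points count as none) (it falls / no change / it rises)

Take first the main step, electrophile + nucleophile to product: each electrophile lost takes one nucleophile, so 1.10 equiv of nucleophile leaves room for 100% of the electrophile to react. Add the free base, supposing that each turn sets free one acid and the free base takes it up. The rate of free base use divided by the rate of electrophile loss is then one, time drops out, and the question reduces to one ratio. This base cover C is 1.43 for zeta, being the equivalents of free base charged per equivalent of electrophile reacted at the end, with the reacted part taken from Tuesday's run, 76.8%. Since C stands above one, this addition takes nothing from the number, and a share of one minus the reciprocal of C, or 30.1% of zeta's free base, is reckoned to remain. Beta has C = 2.86. Tuesday's run, at 1.82, and Wednesday's, at 3.34, ended 1.1 percentage points apart, against a scatter of 0.5 points. The rest is read from the runs: Tuesday's electrophile goes from 24.5% at 10.0 min to 23.2% at 12.0 min. This slowing is carried over as a reading, and the reckoning here puts zeta and beta near Tuesday's reacted part, although zeta's cover lies below those of the two earlier runs.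

The forecast gives 77% (72% to 80%) for zeta, 78% (76% to 80%) for beta, and no change, holding that “the rate is effectively zero order in base here”.

The flasks give 76.9% for zeta and 77.3% for beta, so no change, with a shift of 0.41 points.

    electrophile + nucleophile → acid set free + product (k = 0.380 M⁻¹ s⁻¹)
    nucleophile + acid set free ⇌ protonated nucleophile, settled at all times (K = 57000 M⁻¹)
    acid set free + free base ⇌ salt of the base, settled at all times (K = 1.00 × 10⁶ M⁻¹)
    2 nucleophile → homo dimer (k = 0.0800 M⁻¹ s⁻¹)

Zeta, at a cover of 1.43, kept 31% of its free base at 12.0 min. A neighbour flask like zeta but charged with 0.440 equiv of free base has a cover, reckoned the same way, of 0.573, which is below one. In that neighbour free base is first to run out, with 0.77% of its charge left at 12.0 min, protonated nucleophile stands at 0.00466 M against 2.58 × 10⁻⁴ M in zeta, and 67.6% of the electrophile has reacted against zeta's 76.9%.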